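**Plan**
- Retrosynthesis first cuts the benzyl–O bond on C1 and the two methyl–O bonds, then ring bond C3–C4 of the arene, which turns the benzene ring back into 5-benzyloxy-4-heneicosyl-6-methyl-2-pyranone.
- Enabling feature: the oxygens on C2 and C4 are meta and flank the unsubstituted C3. C3 is therefore the methyl carbon of a methyl ketone (C2) and C4 an ester carbonyl, held cis by the C5=C6 unit; this is the atom pattern of a 6-methyl-2-pyranone with its ring oxygen on C2.
- The pyranone is traced back through enolisation and lactol oxidation to an Achmatowicz pyranone and hence to a 2-(1-hydroxyethyl)-3-heneicosylfuran (furan C2, C3, C4, C5 become arene C1, C6, C5, C4). The last cuts are the C6–chain bond and the furan–carbinol bond.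
- Forward: the two-carbon arm and the C21 chain are attached to 3-bromofuran, the furan is expanded to the six-membered oxygen ring, oxidised and O-benzylated to the 2-pyranone, and the carbocycle arises last from the pyranone.
- Stereochemistry: the target has no stereocentre; the racemic carbinol and lactol centres of the intermediates are erased by oxidation and enolisation.

Key step: step 6

Assumption: ring atoms are numbered as in the target name (C1 carries OH, C2 and C4 the methoxy groups, C6 the chain), and 1-bromoheneicosane is taken as a purchasable C21 building block.

**Step 1**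
Reactants: 1 3-bromofuran; 2 acetaldehyde
Product: 4 1-(3-bromofuran-2-yl)ethanol (racemic), via 3-bromofuran-2-yllithium 3 (not isolated)
Conditions: LiN(i-Pr)2, THF, −78 °C; then MeCHO, −78 → 0 °C; H2O
Reagents that add atoms: none
Why: Directed lithiation followed by 1,2-addition: LiN(i-Pr)2 removes the C2 proton of 3-bromofuran (the α-position acidified by the adjacent bromine) at −78 °C without halogen–lithium exchange, and the furyllithium adds to acetaldehyde to give the carbinol as a racemate whose stereocentre is erased in step 5.

**Step 2**
Reactants: 4 1-(3-bromofuran-2-yl)ethanol; 5 1-bromoheneicosane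
Product: 7 1-(3-heneicosylfuran-2-yl)ethanol (racemic), via heneicosylmagnesium bromide 6 (not isolated)
Conditions: 5, Mg, THF, 50 °C; separately 4, t-BuMgCl (1.0 equiv), THF, 0 °C; then both combined, NiCl2(dppp) (5 mol %), THF, rt → 50 °C; aq NH4Cl
Reagents that add atoms: none
Why: Kumada–Tamao–Corriu coupling: zerovalent nickel formed from NiCl2(dppp) and the Grignard reagent inserts into the furyl C–Br bond, and the bidentate phosphine lets reductive elimination of the primary alkyl group outrun β-hydride elimination, while the alcohol, masked beforehand as its magnesium alkoxide with t-BuMgCl, consumes none of the C21 reagent.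

**Step 3**
Reactants: 7 1-(3-heneicosylfuran-2-yl)ethanol
Product: 8 4-heneicosyl-6-hydroxy-2-methyl-2H-pyran-3(6H)-one (racemic mixture of anomers)
Conditions: mCPBA (1.1 equiv), CH2Cl2, 0 °C → rt
Reagents that add atoms: mCPBA, OOC(=O)c1cccc(Cl)c1
Why: Achmatowicz rearrangement: the peracid oxidises the electron-rich 2,3-bond of the furan, the resulting cis-ene-dione is trapped by the secondary hydroxyl as the six-membered lactol, and the new anomeric centre forms without control, which is immaterial because it is oxidised in step 4.

**Step 4**
Reactants: 8 4-heneicosyl-6-hydroxy-2-methyl-2H-pyran-3(6H)-one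
Product: 9 4-heneicosyl-2-methyl-2H-pyran-3,6-dione (racemic)
Conditions: CrO3, aq H2SO4, acetone–CH2Cl2, 0 °C
Reagents that add atoms: none
Why: Jones oxidation of a lactol to a lactone by hexavalent chromium via the chromate ester of the hemiacetal, a standard follow-up to the Achmatowicz rearrangement that leaves the enone and the α-acyloxy ketone untouched; the dione is taken on crude because it enolises readily.

**Step 5**
Reactants: 9 4-heneicosyl-2-methyl-2H-pyran-3,6-dione; 10 benzyl bromide
Product: 12 5-(benzyloxy)-4-heneicosyl-6-methyl-2H-pyran-2-one, via 4-heneicosyl-5-hydroxy-6-methyl-2H-pyran-2-one 11 (not isolated)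
Conditions: K2CO3, BnBr, DMF, rt
Reagents that add atoms: none
Why: Base-induced enolisation and Williamson O-alkylation: carbonate removes the proton on the methyl-bearing carbon (α to the ketone and vinylogous to the lactone carbonyl), the resulting 5-oxido-2-pyranone is a phenoxide-like aromatic anion that is benzylated on oxygen in DMF, and the last stereocentre of the route disappears.

**Step 6**
Reactants: 12 5-(benzyloxy)-4-heneicosyl-6-methyl-2H-pyran-2-one
Product: 14 4-(benzyloxy)-5-heneicosylbenzene-1,3-diol, via methyl (3E)-4-(benzyloxy)-3-heneicosyl-5-oxohex-3-enoate 13 (not isolated)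
Conditions: NaOMe (6 equiv), degassed MeOH, sealed tube, 140 °C, Ar; then aq HCl, 0 °C
Reagents that add atoms: none
Why: Methoxide adds to the lactone carbonyl of 12 and the ring oxygen leaves as the enolate of the methyl ketone, giving the sodium dienolate of keto ester 13, in which the former pyranone C3=C4 bond still holds the ester carbon and the acetyl-bearing carbon on the same side. Proton exchange with hot methanol makes the less stable terminal enolate at the former 6-methyl carbon available; it attacks the ester carbonyl, methoxide is lost, and the cyclic dione tautomer of 14 enolises twice to the resorcinol dianion, which is an irreversible sink. The closest known chemistry is the alkoxide-induced isomerisation of 4-alkoxy-6-methyl-2-pyranones to 5-alkoxyresorcinols, together with the Claisen (Dieckmann-type) cyclisation of δ-keto esters to cyclohexane-1,3-diones. The benzene ring closes in a 6-(enolexo)-exo-trig mode and the new bond is the one between arene C3 and C4. No stereocentre is formed. The step needs C-acylation through the methyl carbon alone: the internal positions of the delocalised anion cannot reach the ester through a six-membered transition state, geometric drift of the open-chain anion is reversible under these conditions whereas aromatisation is not, and the benzyl ether is inert to methoxide.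

**Step 7**
Reactants: 14 4-(benzyloxy)-5-heneicosylbenzene-1,3-diol
Product: 15 2-(benzyloxy)-1-heneicosyl-3,5-dimethoxybenzene
Conditions: MeI, K2CO3, acetone, reflux, Ar
Reagents that add atoms: iodomethane, CI
Why: Williamson ether synthesis: both phenols are deprotonated by K2CO3 and methylated on oxygen by iodomethane in acetone, conditions under which the benzyl ether is inert and C-methylation of the ring is not expected to compete.

**Step 8**
Reactants: 15 2-(benzyloxy)-1-heneicosyl-3,5-dimethoxybenzene
Product: 16 6-heneicosyl-2,4-dimethoxyphenol
Conditions: H2 (1 atm), Pd/C, EtOAc–EtOH, rt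
Reagents that add atoms: none
Why: Catalytic hydrogenolysis: the benzylic C–O bond is cleaved on zerovalent palladium at room temperature and one atmosphere, which leaves the methyl ethers, the arene and the saturated chain unchanged and frees the C1 phenol.

**Compound list**
1 | 3-bromofuran | Brc1ccoc1 | starting material
2 | acetaldehyde | CC=O | starting material
3 | 3-bromofuran-2-yllithium (formed in situ) | [Li]c1occc1Br | intermediate
4 | 1-(3-bromofuran-2-yl)ethanol (racemic) | CC(O)c1occc1Br | intermediate
5 | 1-bromoheneicosane | CCCCCCCCCCCCCCCCCCCCCBr | starting material
6 | heneicosylmagnesium bromide (formed in situ) | CCCCCCCCCCCCCCCCCCCCC[Mg]Br | intermediate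
7 | 1-(3-heneicosylfuran-2-yl)ethanol (racemic) | CCCCCCCCCCCCCCCCCCCCCc1ccoc1C(C)O | intermediate
8 | 4-heneicosyl-6-hydroxy-2-methyl-2H-pyran-3(6H)-one (racemic, anomer mixture) | CCCCCCCCCCCCCCCCCCCCCC1=CC(O)OC(C)C1=O | intermediate
9 | 4-heneicosyl-2-methyl-2H-pyran-3,6-dione (racemic) | CCCCCCCCCCCCCCCCCCCCCC1=CC(=O)OC(C)C1=O | intermediate
10 | benzyl bromide | BrCc1ccccc1 | starting material
11 | 4-heneicosyl-5-hydroxy-6-methyl-2H-pyran-2-one (formed in situ) | CCCCCCCCCCCCCCCCCCCCCC1=CC(=O)OC(C)=C1O | intermediate
12 | 5-(benzyloxy)-4-heneicosyl-6-methyl-2H-pyran-2-one | CCCCCCCCCCCCCCCCCCCCCC1=CC(=O)OC(C)=C1OCc2ccccc2 | intermediate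
13 | methyl (3E)-4-(benzyloxy)-3-heneicosyl-5-oxohex-3-enoate (formed in situ as its sodium dienolate) | COC(=O)C/C(CCCCCCCCCCCCCCCCCCCCC)=C(OCc1ccccc1)\C(C)=O | intermediate
14 | 4-(benzyloxy)-5-heneicosylbenzene-1,3-diol | CCCCCCCCCCCCCCCCCCCCCc1cc(O)cc(O)c1OCc2ccccc2 | intermediate
15 | 2-(benzyloxy)-1-heneicosyl-3,5-dimethoxybenzene | CCCCCCCCCCCCCCCCCCCCCc1cc(OC)cc(OC)c1OCc2ccccc2 | intermediate
16 | 6-heneicosyl-2,4-dimethoxyphenol | CCCCCCCCCCCCCCCCCCCCCc1cc(OC)cc(OC)c1O | target

**Totals**
Total step count: 8. Longest linear sequence: 8 steps (from 3-bromofuran; the Grignard reagent is made in the flask within step 2).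

**Steps most likely to fail**

1. Step 6. The ring-opened dienolate may persist as a delocalised anion whose ester carbonyl is deactivated, so that acylation through the methyl carbon does not set in below temperatures at which the benzyl ether is cleaved, and acidification then merely relactonises the material. The fallback gives up the pyranone and builds the arene by classical substitution chemistry. It sets out from Grignard reagent 6 (made from bromide 5). Kumada coupling with commercial 1-bromo-3,5-dimethoxybenzene (NiCl2(dppp), THF) should give 1-heneicosyl-3,5-dimethoxybenzene F1. Vilsmeier–Haack formylation (POCl3, DMF) is expected ortho to the chain and para to a methoxy group, giving 2-heneicosyl-4,6-dimethoxybenzaldehyde F2. Baeyer–Villiger (Dakin-type) oxidation with mCPBA in CH2Cl2 should give 2-heneicosyl-4,6-dimethoxyphenyl formate F3. Cleavage of the formate with aq KOH in MeOH returns to the route at target 16.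

2. Step 5. Under basic conditions the ambident anion may be benzylated on the methyl-bearing carbon, or the ene-dione may self-condense before it enolises. The fallback moves the alkylation away from enolate chemistry. It sets out from dione 9, which is tautomerised with a catalytic amount of Et3N in CH2Cl2, and hydroxypyranone 11 is isolated. The neutral enol is then benzylated under acid catalysis with benzyl 2,2,2-trichloroacetimidate and catalytic TfOH in CH2Cl2–cyclohexane, where reaction on oxygen is the only pathway expected. The route is rejoined at 12; no compound outside the list is made.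

3. Step 2. The neighbouring alkoxide may inhibit the nickel catalyst or deliver hydride, leading to hydrodebromination, and the Grignard reagent may homocouple. The fallback changes the order of bond formation. It sets out from 3-bromofuran 1, which is coupled with Grignard reagent 6 under the same nickel catalysis to give 3-heneicosylfuran F4. Vilsmeier–Haack formylation (POCl3, DMF), which for 3-alkylfurans takes place at C2, should give 3-heneicosylfuran-2-carbaldehyde F5. Addition of MeMgBr in THF returns to the route at 7.

**Further compounds**
F1 | step 6 | 1-heneicosyl-3,5-dimethoxybenzene | CCCCCCCCCCCCCCCCCCCCCc1cc(OC)cc(OC)c1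
F2 | step 6 | 2-heneicosyl-4,6-dimethoxybenzaldehyde | CCCCCCCCCCCCCCCCCCCCCc1cc(OC)cc(OC)c1C=O
F3 | step 6 | 2-heneicosyl-4,6-dimethoxyphenyl formate | CCCCCCCCCCCCCCCCCCCCCc1cc(OC)cc(OC)c1OC=O
F0 | step 5 | none | none
F4 | step 2 | 3-heneicosylfuran | CCCCCCCCCCCCCCCCCCCCCc1ccoc1
F5 | step 2 | 3-heneicosylfuran-2-carbaldehyde | CCCCCCCCCCCCCCCCCCCCCc1ccoc1C=O
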